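All runs stem from a simulated flask from invented constants; noise was put on by code.

The amber run shows L from its first reading, 2.5% at 0.833 min, and the violet run, with more J on the same D, stands a little lower at 4.00 min. I read this as each J taking one D early, with the addition of D to Z as the rate-limiting step, so L should follow the D that remains.

| flask | J | D | remark | time |
|---|---|---|---|---|
| amber | 0.40 M | 2.4 M | run made earlier |  |
| violet | 0.60 M | 2.4 M | run made earlier |  |
| flask | 0.80 M | 2.40 M |  | 10 min |

- amber (time / min: L / %): 0.833: 2.5; 2.50: 7.8; 4.00: 12.4; 6.00: 16.6; 10.0: 20.4; 12.0: 21.9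
- violet (time / min: L / %): 2.00: 5.7; 4.00: 11.6; 6.00: 16.2; 8.00: 18.2; 10.0: 19.1; 12.0: 21.4

(each reading ± 0.5 percentage points)

- the numbers in the tables scatter with a standard deviation of 0.5 percentage points
- what may be going on: J + D -> Z; D + Z -> L; D + L -> Q; D + Q -> X; D <-> G; L <-> E

* equivalents of D to J, everything else as given, that leave most L at 10 min
* the amount of L then, in percent of the J charged
* the amount of L with the amounts as given

Does one quantity bring the two runs together? I try the charge of D less the charge of J, 2.00 M in amber, and call it spare D; equal spare D times minutes should mean equal L. Violet has 1.80 M, so its 10.0 min should read like amber at 9.00 min. Between amber's readings that is 19.4%; violet reads 19.1%, with a scatter of 0.5 percentage points.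

So what does the flask hold? It has 1.60 M spare, 0.800 of amber's, so its 10 min match amber at 8.00 min, and I expect 18.5% of L.

How far can more D go? To match amber's last reading, 21.9%, at 10 min, the flask needs on this reckoning 2.40 M spare, or 4.00 equivalents. Amber's readings still rise at their end, so I put the best above those equivalents.

The forecast gives 18% as charged and 23.5% at 6 equiv, on the ground that the flask “has about 1.6 M D left, so its clock runs at 0.8 of amber's”.

The flask gives 18.1%, and the most L, 26.1%, comes at 6.32 equiv.

    J + D → Z (k = 0.0130 M⁻¹ s⁻¹)
    D + Z → L (k = 5.60 × 10⁻⁴ M⁻¹ s⁻¹)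
    D + L → Q (k = 6.50 × 10⁻⁴ M⁻¹ s⁻¹)
    D + Q → X (k = 0.0170 M⁻¹ s⁻¹)
    D ⇌ G (K = 0.310, k = 0.0210 s⁻¹)
    L ⇌ E (K = 1.40, k = 0.00120 s⁻¹)

Of the flask's 1.60 M spare D, 0.988 M stands as D and 0.308 M as G at 10.0 min, and the other 0.304 M has gone into L and what lies beyond it. The neighbour flask, charged with 0.96 M of D, has 0.160 M spare, 0.0800 of amber's, so its 10 min match amber at 0.800 min, next to the first reading of 2.5% at 0.833 min. That neighbour flask gives 3.97% of L, more than that reading, and it still holds 11% of its J unbound, with 16% of its D left.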